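**Strategy.** The upper pyran ring (O1, C2, C3, C4, C4a, C8a) is disconnected at O1–C2. Its C2–C3–C4 chain is flanked by three electron-rich arenes (B ring on C2, A ring and the epigallocatechin D ring on C4). It can therefore pass through a 1,1,3-triarylallyl cation, which is a protonated vinyl o-quinone methide. The precursor is an acyclic tertiary allylic alcohol, made by 1,2-addition of an 8-lithiated epigallocatechin to a 2'-hydroxychalcone. A chiral Brønsted acid ionises it. In one operation the random carbinol centre is erased, the A-ring phenol closes onto C2, and C2 is set. The remaining C3=C4 alkene then relays C2 to C3 and C4 by syn hydroboration.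

Key step: step 5

Convention: flavan numbering is used. Upper unit: rings A (resorcinol), B (pyrogallol), C (pyran). Lower unit: rings D (phloroglucinol), E (pyrogallol), F (pyran). G is the galloyl ring. The target is robinetinidol-(4α→8)-(−)-epigallocatechin 3-O-gallate, with the upper unit 2R,3S,4S and the lower unit 2R,3R.

The catalyst of step 5 is used as the enantiomer that delivers the (2S)-chromene; both catalyst enantiomers are equally available.

Step 1
Reactants: 1 4'-benzyloxy-2'-hydroxyacetophenone; 2 3,4,5-tris(benzyloxy)benzaldehyde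
Product: 3 (E)-4'-benzyloxy-2'-hydroxy-3,4,5-tris(benzyloxy)chalcone
Conditions: KOH, EtOH/THF, rt; then 1 M HCl
Reagents that add atoms: none
Why: Claisen–Schmidt condensation, in which aldol addition and E1cB dehydration give the conjugated (E)-enone, while the substrate stays an open phenoxide in strong base and so does not cyclise to the flavanone.

Step 2
Reactants: 4 (−)-epigallocatechin (2R,3R)
Product: 5 5,7,3',4',5'-penta-O-benzyl-(−)-epigallocatechin
Conditions: BnBr, K2CO3, DMF, argon, 0 °C to rt
Reagents that add atoms: benzyl bromide, BrCc1ccccc1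
Why: Williamson etherification, in which K2CO3 deprotonates only the five phenols so that the secondary 3-OH stays free, and cold work under argon suppresses pyrogallol autoxidation and base-induced C2 epimerisation, which becomes impossible once the 4'-OH is capped.

Step 3
Reactants: 5 penta-O-benzyl-epigallocatechin
Product: 6 8-bromo-5,7,3',4',5'-penta-O-benzyl-(−)-epigallocatechin
Conditions: NBS (1 equiv), CH2Cl2, −78 to 0 °C, dark
Reagents that add atoms: N-bromosuccinimide, O=C1CCC(=O)N1Br
Why: Electrophilic aromatic bromination, in which the phloroglucinol-type D ring is by far the most nucleophilic arene, and benzylated flavan-3-ols are known to react with one equivalent of NBS at C8 rather than at C6, which lies between two benzyloxy groups.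

Step 4
Reactants: 6 8-bromo-penta-O-benzyl-epigallocatechin; 3 chalcone
Product: 9 (E)-1-[4-(benzyloxy)-2-hydroxyphenyl]-1-(penta-O-benzyl-epigallocatechin-8-yl)-3-[3,4,5-tris(benzyloxy)phenyl]prop-2-en-1-ol (both carbinol epimers), via 3-O,8-dilithio species 7 (not isolated), via sodium phenoxide of the chalcone 8 (not isolated)
Conditions: 6, n-BuLi (2 equiv), THF, −78 °C; separately 3, NaH, THF, 0 °C; 8 cannulated into 7, −78 to −40 °C; H2O quench at −78 °C; Et3N-deactivated silica
Reagents that add atoms: n-butyllithium, [Li]CCCC (lithium in 7 only); sodium hydride, [Na+].[H-] (sodium in 8 only)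
Why: Halogen–lithium exchange followed by kinetic 1,2-addition of a hard aryllithium to a non-enolisable enone carbonyl, in which pre-forming both oxyanions prevents protonation of the aryllithium, and the new carbinol centre may form as a mixture because step 5 erases it.

Step 5
Reactants: 9 tertiary allylic alcohol
Product: 11 (2S)-7-benzyloxy-2-[3,4,5-tris(benzyloxy)phenyl]-4-(penta-O-benzyl-epigallocatechin-8-yl)-2H-chromene, via vinyl o-quinone methide 10 (not isolated)
Conditions: 3,3'-bis(2,4,6-triisopropylphenyl)-1,1'-binaphthyl-2,2'-diyl N-triflylphosphoramide (10 mol %, enantiomer as required for 11), 4 Å MS, toluene, −78 °C, dark; Et3N quench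
Reagents that add atoms: none
Why: The strong chiral acid protonates the tertiary, doubly benzylic and allylic hydroxyl of 9, water leaves, and the resulting 1,1,3-triarylallyl cation (the O-protonated form of 10) stays paired with the chiral phosphoramide anion and hydrogen-bonded to it through the A-ring OH. The closest known reaction type is the chiral N-triflylphosphoramide-catalysed intramolecular allylic substitution (SN1') of 2-(1-hydroxyallyl)phenols to 2-aryl-2H-chromenes. The pyran ring closes by 6-endo-trig attack of the phenol oxygen on the distal allyl terminus C2, which is the same event as a disrotatory oxa-6π electrocyclisation of 10. The only new stereocentre, C2, is set by the chiral counter-anion, which shields one face of the planar cation, and both carbinol epimers of 9 converge on that cation. Selectivity is needed among the oxygen nucleophiles and against Friedel–Crafts closure to an indene: the D-ring 7-OH is benzylated so the isomeric pyran cannot form, the lower 3-OH could only close a nine-membered ring, both D-ring ortho carbons are substituted, and the free A-ring ortho carbon C5 is meta to both oxygen donors. Low temperature, exclusion of light and the amine quench keep the closure kinetic, since the product can reopen to 10.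

Step 6
Reactants: 11 chromene; 12 3,4,5-tris(benzyloxy)benzoic acid
Product: 13 3-O-[3,4,5-tris(benzyloxy)benzoyl] ester of 11 (ester on the lower F-ring C3)
Conditions: DCC, DMAP (cat.), CH2Cl2, 0 °C to rt, dark
Reagents that add atoms: none
Why: Steglich esterification, in which the axial 3-OH of the lower F ring is the only hydroxyl left in 11, so no differentiation from the later upper 3-OH is needed, and the mildly basic medium does not reopen the chromene.

Step 7
Reactants: 13 galloylated chromene
Product: 15 dodeca-O-benzyl robinetinidol-(4α→8)-epigallocatechin 3-O-gallate (upper 2R,3S,4S with free 3-OH), via C3-borane 14 (not isolated)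
Conditions: BH3·SMe2, THF, 0 °C to rt, dark; then NaBO3·4H2O, THF/H2O, rt
Reagents that add atoms: borane–dimethyl sulfide, C[S+](C)[BH3-] (boron in 14 only); sodium perborate, [Na+].[Na+].O[B-]1(O)OO[B-](O)(O)OO1 (the C3 oxygen)
Why: Hydroboration–oxidation, in which the concerted syn addition places boron on the less substituted C3 and hydrogen on the diaryl-substituted C4 from the face anti to the C2 B ring, and oxidation with retention gives the 2,3-trans-3,4-trans array (3S,4S), just as flav-3-enes give 2,3-trans-flavan-3-ols and 1-arylcyclohexenes give trans-2-arylcyclohexanols, while perborate spares the gallate ester.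

Step 8
Reactants: 15 dodecabenzyl ether
Product: 16 robinetinidol-(4α→8)-(−)-epigallocatechin 3-O-gallate (target)
Conditions: H2 (1 atm), 20% Pd(OH)2/C, THF/MeOH, rt; filtration under argon, Sephadex LH-20
Reagents that add atoms: none
Why: Catalytic hydrogenolysis of all twelve benzyl ethers under neutral conditions, standard for benzylated flavan-3-ol gallates and proanthocyanidins, leaves the ester, both O1–C2 bonds, the C4–C8 bond and all five stereocentres untouched.

**Compound list**

1 | 4'-benzyloxy-2'-hydroxyacetophenone | CC(=O)c1ccc(OCc2ccccc2)cc1O | starting material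
2 | 3,4,5-tris(benzyloxy)benzaldehyde | O=Cc1cc(OCc2ccccc2)c(OCc2ccccc2)c(OCc2ccccc2)c1 | starting material
3 | (E)-4'-benzyloxy-2'-hydroxy-3,4,5-tris(benzyloxy)chalcone | O=C(/C=C/c1cc(OCc2ccccc2)c(OCc2ccccc2)c(OCc2ccccc2)c1)c1ccc(OCc2ccccc2)cc1O | intermediate
4 | (−)-epigallocatechin (2R,3R) | O[C@@H]1Cc2c(O)cc(O)cc2O[C@@H]1c1cc(O)c(O)c(O)c1 | starting material
5 | 5,7,3',4',5'-penta-O-benzyl-(−)-epigallocatechin | O[C@@H]1Cc2c(OCc3ccccc3)cc(OCc3ccccc3)cc2O[C@@H]1c1cc(OCc2ccccc2)c(OCc2ccccc2)c(OCc2ccccc2)c1 | intermediate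
6 | 8-bromo-penta-O-benzyl-(−)-epigallocatechin | O[C@@H]1Cc2c(OCc3ccccc3)cc(OCc3ccccc3)c(Br)c2O[C@@H]1c1cc(OCc2ccccc2)c(OCc2ccccc2)c(OCc2ccccc2)c1 | intermediate
7 | 3-O,8-dilithio species from 6 (not isolated) | [Li]O[C@@H]1Cc2c(OCc3ccccc3)cc(OCc3ccccc3)c([Li])c2O[C@@H]1c1cc(OCc2ccccc2)c(OCc2ccccc2)c(OCc2ccccc2)c1 | intermediate
8 | sodium phenoxide of chalcone 3 (not isolated) | [Na+].[O-]c1cc(OCc2ccccc2)ccc1C(=O)/C=C/c1cc(OCc2ccccc2)c(OCc2ccccc2)c(OCc2ccccc2)c1 | intermediate
9 | tertiary 1,1,3-triaryl allylic alcohol, both carbinol epimers | O[C@@H]1Cc2c(OCc3ccccc3)cc(OCc3ccccc3)c(C(O)(/C=C/c3cc(OCc4ccccc4)c(OCc4ccccc4)c(OCc4ccccc4)c3)c3ccc(OCc4ccccc4)cc3O)c2O[C@@H]1c1cc(OCc2ccccc2)c(OCc2ccccc2)c(OCc2ccccc2)c1 | intermediate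
10 | vinyl o-quinone methide, styryl group cis to the carbonyl (not isolated) | O[C@@H]1Cc2c(OCc3ccccc3)cc(OCc3ccccc3)c(C(/C=C/c3cc(OCc4ccccc4)c(OCc4ccccc4)c(OCc4ccccc4)c3)=C3\C=CC(OCc4ccccc4)=CC3=O)c2O[C@@H]1c1cc(OCc2ccccc2)c(OCc2ccccc2)c(OCc2ccccc2)c1 | intermediate
11 | (2S)-2,4-diaryl-2H-chromene with free lower 3-OH | O[C@@H]1Cc2c(OCc3ccccc3)cc(OCc3ccccc3)c(C3=C[C@@H](c4cc(OCc5ccccc5)c(OCc5ccccc5)c(OCc5ccccc5)c4)Oc4cc(OCc5ccccc5)ccc43)c2O[C@@H]1c1cc(OCc2ccccc2)c(OCc2ccccc2)c(OCc2ccccc2)c1 | intermediate
12 | 3,4,5-tris(benzyloxy)benzoic acid | OC(=O)c1cc(OCc2ccccc2)c(OCc2ccccc2)c(OCc2ccccc2)c1 | starting material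
13 | galloylated (2S)-chromene | O=C(O[C@@H]1Cc2c(OCc3ccccc3)cc(OCc3ccccc3)c(C3=C[C@@H](c4cc(OCc5ccccc5)c(OCc5ccccc5)c(OCc5ccccc5)c4)Oc4cc(OCc5ccccc5)ccc43)c2O[C@@H]1c1cc(OCc2ccccc2)c(OCc2ccccc2)c(OCc2ccccc2)c1)c1cc(OCc2ccccc2)c(OCc2ccccc2)c(OCc2ccccc2)c1 | intermediate
14 | C3-borane, boron trans to both aryl groups (not isolated) | O=C(O[C@@H]1Cc2c(OCc3ccccc3)cc(OCc3ccccc3)c([C@@H]3c4ccc(OCc5ccccc5)cc4O[C@H](c4cc(OCc5ccccc5)c(OCc5ccccc5)c(OCc5ccccc5)c4)[C@H]3B)c2O[C@@H]1c1cc(OCc2ccccc2)c(OCc2ccccc2)c(OCc2ccccc2)c1)c1cc(OCc2ccccc2)c(OCc2ccccc2)c(OCc2ccccc2)c1 | intermediate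
15 | dodeca-O-benzyl robinetinidol-(4α→8)-epigallocatechin 3-O-gallate | O=C(O[C@@H]1Cc2c(OCc3ccccc3)cc(OCc3ccccc3)c([C@@H]3c4ccc(OCc5ccccc5)cc4O[C@H](c4cc(OCc5ccccc5)c(OCc5ccccc5)c(OCc5ccccc5)c4)[C@H]3O)c2O[C@@H]1c1cc(OCc2ccccc2)c(OCc2ccccc2)c(OCc2ccccc2)c1)c1cc(OCc2ccccc2)c(OCc2ccccc2)c(OCc2ccccc2)c1 | intermediate
16 | robinetinidol-(4α→8)-(−)-epigallocatechin 3-O-gallate | O=C(O[C@@H]1Cc2c(O)cc(O)c([C@@H]3c4ccc(O)cc4O[C@H](c4cc(O)c(O)c(O)c4)[C@H]3O)c2O[C@@H]1c1cc(O)c(O)c(O)c1)c1cc(O)c(O)c(O)c1 | target

**Total step count:** 8. **Longest linear sequence:** 7 steps (4 → 5 → 6 → 9 → 11 → 13 → 15 → 16).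

**Steps most likely to fail**

Step 5.
- What may go wrong: the facial selectivity at C2 may erode in three ways. These are uncatalysed background ionisation of the very labile carbinol, acid- or light-induced reopening of the product, and a mismatch between the catalyst pocket and the bulky chiral epigallocatechin unit.
- Fallback: catalyst control is replaced by resolution through the built-in chiral unit. Starting from 9, the same O1–C2 closure is run with an achiral acid (PPTS, CH2Cl2, 0 °C). Chromene 11 then forms beside its C2 epimer, the (2R)-chromene F1.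
- The two are diastereomers because the lower unit is enantiopure, so they are separated by chromatography or crystallisation.
- F1 is recycled by irradiation at 365 nm. This opens it electrocyclically to 10, whose thermal closure regenerates the mixture. The route is rejoined at 11.

Step 4.
- What may go wrong: carbonyl addition to the anionic, deactivated phenoxide-enone may be slow. That would leave room for conjugate addition or for protonation of the hindered aryllithium.
- Fallback: a neutral electrophile is used instead. Starting from 3, O-allylation (allyl bromide, K2CO3, DMF) gives the 2'-O-allyl chalcone F2.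
- Species 7, made from 6 as before, adds to F2 to give the O-allyl tertiary alcohol F3.
- Neutral deallylation (Pd(PPh3)4 cat., morpholine, THF, rt) frees the phenol without ionising the carbinol. The route is rejoined at 9.

Step 7.
- What may go wrong: borane addition may be slow or poorly face-selective, because the orthogonal D ring shields the alkene. Forcing conditions invite β-elimination of boron with O1 (opening of the pyran) and reduction of the ester.

**Further compounds**

F1 | step 5 | (2R)-chromene, C2 epimer of 11 | O[C@@H]1Cc2c(OCc3ccccc3)cc(OCc3ccccc3)c(C3=C[C@H](c4cc(OCc5ccccc5)c(OCc5ccccc5)c(OCc5ccccc5)c4)Oc4cc(OCc5ccccc5)ccc43)c2O[C@@H]1c1cc(OCc2ccccc2)c(OCc2ccccc2)c(OCc2ccccc2)c1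
F2 | step 4 | (E)-2'-allyloxy-4'-benzyloxy-3,4,5-tris(benzyloxy)chalcone | C=CCOc1cc(OCc2ccccc2)ccc1C(=O)/C=C/c1cc(OCc2ccccc2)c(OCc2ccccc2)c(OCc2ccccc2)c1
F3 | step 4 | O-allyl ether of 9 at the A-ring phenol, both carbinol epimers | O[C@@H]1Cc2c(OCc3ccccc3)cc(OCc3ccccc3)c(C(O)(/C=C/c3cc(OCc4ccccc4)c(OCc4ccccc4)c(OCc4ccccc4)c3)c3ccc(OCc4ccccc4)cc3OCC=C)c2O[C@@H]1c1cc(OCc2ccccc2)c(OCc2ccccc2)c(OCc2ccccc2)c1
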